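## Structural features

The target is a bicyclic halimane-type diterpenoid: a cyclohexenone ring A (C1, C2, C3, C4, C5, C10) is fused through the C5–C10 bond to a cyclohexane ring B (C5 to C10), and C9 carries a five-carbon chain (C11 to C15) ending in a primary alcohol. Ring A holds the enone (C2 ketone, C1=C10 alkene, C10 being the sp2 ring-fusion carbon) and the quaternary C4 (methyl, methyl ester) next to the tertiary C5. Ring B holds the contiguous pair C8 (methyl, hydrogen) and quaternary C9 (methyl, chain). The two ring B methyls are cis to each other and trans to C5–H, the ester is cis to C5–H, and C13 is remote; the descriptors are 4S, 5S, 8R, 9S, 13R. Fragile points are the γ-hydrogen at C5 of the enone (base can epimerise C5 or move the alkene), the pair methyl ester/primary alcohol, and any acid-labile protecting group once cations are involved. The real difficulty is the quaternary C9, wedged between the C8 stereocentre and the sp2 C10 and far from any group that could help to build it. The key step exploits exactly this: a C9 methyl beside a C8 hydrogen and an sp2 C10 is what remains when a trans-fused decalin C8 cation bearing a C10 methyl passes its charge back to C10 by a C9-to-C8 hydride shift and a C10-to-C9 methyl shift. Ring B and both of its stereocentres can therefore come from a ring A 1-methylcyclohexene carrying an (E)-C8=C9 alkene on C5. The C2 oxygen sits on the only allylic methylene of the C1=C10 alkene and can be added last, and C13 with the C15 oxygen maps onto (R)-citronellol.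

## Logic of the disconnections

**28 back to 26.** The last bonds made are heteroatom bonds: the C2=O of the enone (27 from 26) and the free C15 hydroxyl (28 from 27). Cutting the C2 oxygen leaves 26, whose only alkene has a single allylic methylene, C2, and keeps the sensitive enone out of the cationic step. The chain oxygen stays acetylated from 25 to 27 because an acetate tolerates strong acid and hexavalent chromium. The forward demands are an allylic oxidation that takes C2–H and not the tertiary C5–H, and a deacetylation that spares the methyl ester and the C5 γ-hydrogen.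

**26 back to 25.** The C9–C10 ring bond is cut and, in the same move, the C9 methyl is returned to C10 and the C8 hydrogen to C9. Ring B opens to an (E)-C8=C9 alkene and C10 becomes the methyl-bearing carbon of the ring A alkene. This removes ring B, the quaternary C9 and two stereocentres at once and leaves a monocyclic 1,5-diene with only C4, C5 and C13 stereogenic. The demand is the heaviest of the route: one acid treatment must protonate the ring alkene, close ring B trans, let two 1,2-shifts outrun proton loss, and end by loss of a C1 proton.

**25 back to 21.** The C1–H bond of the ring alkene is traced to a C1–O bond: 25 from 23 by exchange of silyl for acetyl, 23 from the enol triflate 22, 22 from the silyl enol ether 21. The C1=C10 alkene is thus placed by an enolate of defined regiochemistry and not by an elimination or an equilibrating enolisation. The demand is that the enolate is released and sulfonylated without equilibration and that the triflate is reduced without touching the chain alkene.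

**21 back to 9 and 19.** The C5–C6 bond is cut between the ring A enone 9 and the Grignard reagent 20 derived from 19. C5 is the β-carbon of an enone whose enolate is exactly the C1/C10 enolate needed, and the two fragments are of similar size. The demand is a 1,4-addition to a β-carbon next to a quaternary centre in an α-methyl enone, on the face anti to the ester.

**9 back to 7.** The C10–CH3 bond is cut by way of the C10–I bond of 8. Placing the methyl on the enone before the conjugate addition means the later enolate already carries it on the right carbon. The demand is α-halogenation and cross-coupling on a hindered enone.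

**7 back to 1 and 2.** The ester carbon is traced through the acid 6 to the alcohol 5, and ring A through 4 and 3 to 1 and 2 by cutting C4–C5 and C2–C3 (retro-Diels–Alder). This makes the quaternary C4 enantioselectively from two achiral commercial compounds and puts the ring carbonyl at C1, para to C4, where the enolate chemistry needs it. The demand is catalyst control of the enal face and reduction of the aldehyde of 3 before the adduct is unmasked.

**19 back to 10.** The chain is traced from 19 to 18 (C6–Br to C6–O), 18 to 16 (anti-Markovnikov hydration, C6–O), 16 to 15 (C6=C7, one-carbon Wittig), 15 to 13 and 14 (C8=C9), and 13 to 11 and 10 (C9 is the alkene carbon of the chiral-pool alcohol). C13 is bought, and the alkene geometry comes from a stabilised ylide. The demand is high (E) purity at C8=C9, because that geometry becomes the C8 and C9 configurations.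

## Other disconnections considered

**Alternative 1:** The cut removes C3–C4 and C5–C10 together, opening both rings to the acyclic triene A1, in which an (E)-2-methyl enal (C4=C5) is tied through C6–C7–C8–C9 to a 2-silyloxy diene (C3=C2–C1=C10). Forward, an intramolecular Diels–Alder reaction of A1 would give the trans-fused silyl enol ether A2 with the C4 aldehyde.
- In its favour: two rings and two C–C bonds form in one thermal step. The cis relation of the C4 carbonyl group to C5–H follows stereospecifically from the (E) enal, which is better than the chosen plan, where it rests on the facial preference of a conjugate addition. The C2 oxygen is built in, so the enone would follow from A2 by Saegusa–Ito dehydrogenation with Pd(OAc)2 instead of a late allylic C–H oxidation, again the better on that point.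
- Against it here: the cycloaddition does nothing for the hardest part, since A1 must already contain the C8/C9 pair on an open chain. Its facial course would be governed only by C9, whose methyl and CH2 substituents differ little in size. The aldehyde must still be oxidised to the ester.
- Comparison: mechanistically it is the safer (a concerted step with no competing proton losses). Structurally it moves the problem into the acyclic precursor. In step count it would probably be longer.

**Alternative 2:** The cut is made in ring B alone: C8–CH3 and C9–C11 are disconnected from a cyclohexanone whose carbonyl carbon is C10, leading to the enone A3 and the allylic bromide A4. Forward, copper-catalysed asymmetric conjugate methylation of A3 would set C8, and alkylation of the resulting C9 enolate by A4 anti to the new methyl would give A5; no ring closes.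
- In its favour: it attacks the C8/C9 pair first with a well-established reaction class, so on certainty of C8 and C9 it is better than the chosen plan, and it is very short up to A5.
- Against it here: ring A with the C4 quaternary ester and C5 must then be annulated onto the C10 ketone beside the new quaternary C9, forming C4–C5 between two congested carbons with two more stereocentres to control. C13 is absent from A5 and would need a later catalyst-controlled hydrogenation, where the chosen plan takes it from the chiral pool.
- Comparison: structurally it secures ring B and leaves ring A open, the reverse of the chosen plan. Its key step is mechanistically the more reliable. In steps it would be shorter at the start and longer at the end, at best equal overall.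

**Alternative 3:** The cut removes C4–C5 and C2–C3 of ring A from the ring B diene A6 (C5=C10–C1=C2, with C8 and C9 in place) and methacrolein 2. Forward, a catalyst-controlled Diels–Alder reaction would close ring A and give the aldehyde A7, which has the C1=C10 alkene of 26.
- In its favour: the alkene position is dictated by the pericyclic mechanism, so the choice between C1–H and C5–H that burdens the chosen key step does not arise; on this point the alternative is clearly the better. C4 and C5 form together, and from A6 the target would be four or five steps away, which makes it the equal of the chosen plan, or shorter, if A6 is reached through A5.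
- Against it here: A6 must carry the C8/C9 pair. The substituents at the diene terminus C5 and at C10 direct the dienophile in opposite senses. The diene faces differ only by the methyl and CH2 groups on the adjacent quaternary C9. The endo/exo preference of an α-methyl enal decides C4 and is often low. C2 still needs the same allylic oxidation (equal).
- Comparison: it trades one uncertain cationic step for a cycloaddition with three simultaneous selectivity demands on a hindered diene; both reach the same bicyclic alkene skeleton.

The chosen plan is kept because it is the only one in which the C8/C9 pair is an output of the key step, copied from one alkene geometry and one existing ring centre, and not an input that has to be made beforehand.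

Key step: step 17

Assumption: the (R,R) enantiomer of the diol catalyst in step 1 is taken to give the (S) configuration at the quaternary carbon of 3; if the sense of induction is the opposite, the (S,S) catalyst is used with no other change.

Atom numbers C1 to C15 and C18 (ester carbon) are those of the target throughout.

## Steps

Step 1
Reactants: 1 (E)-1-(dimethylamino)-3-(tert-butyldimethylsilyloxy)buta-1,3-diene; 2 methacrolein
Product: 4 [(1S,2R)-4-(tert-butyldimethylsilyloxy)-2-(dimethylamino)-1-methylcyclohex-3-en-1-yl]methanol, via cycloadduct aldehyde 3 (not isolated)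
Conditions: (R,R)-1-naphthyl-TADDOL (20 mol%), toluene, −80 °C; then LiAlH4, Et2O, −80 °C to rt
Reagents that add atoms: none
Why: Hydrogen-bond-catalysed asymmetric Diels–Alder reaction of an aminosiloxydiene with an α-substituted enal; the amino terminus bonds to the enal α-carbon (C4–C5) and the CH2 terminus to the β-carbon (C2–C3), and the diol-bound enal is attacked on its open face, which sets the quaternary C4. Hydride reduction in the same flask removes the neopentyl aldehyde before the enamine-type adduct is unmasked; the amino-bearing centre is lost in step 2.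

Step 2
Reactants: 4 [(1S,2R)-4-(tert-butyldimethylsilyloxy)-2-(dimethylamino)-1-methylcyclohex-3-en-1-yl]methanol
Product: 5 (S)-4-(hydroxymethyl)-4-methylcyclohex-2-en-1-one
Conditions: HF (aq.), MeCN, 0 °C to rt
Reagents that add atoms: none
Why: Desilylation of the silyl enol ether gives the β-amino ketone, which loses dimethylamine by E1cB elimination to the enone; C4 is not touched.

Step 3
Reactants: 5 (S)-4-(hydroxymethyl)-4-methylcyclohex-2-en-1-one
Product: 6 (S)-1-methyl-4-oxocyclohex-2-ene-1-carboxylic acid
Conditions: CrO3, H2SO4, H2O, acetone, 0 °C
Reagents that add atoms: water, O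
Why: Jones oxidation takes the neopentyl primary alcohol through the aldehyde hydrate to the acid; the enone and the quaternary centre are inert to acidic hexavalent chromium.

Step 4
Reactants: 6 (S)-1-methyl-4-oxocyclohex-2-ene-1-carboxylic acid
Product: 7 methyl (S)-1-methyl-4-oxocyclohex-2-ene-1-carboxylate
Conditions: MeI, K2CO3, DMF, rt
Reagents that add atoms: iodomethane, CI
Why: Carboxylate O-alkylation (SN2) esterifies the hindered acid without acid or heat, which avoids decarboxylation of the vinylogous β-keto acid.

Step 5
Reactants: 7 methyl (S)-1-methyl-4-oxocyclohex-2-ene-1-carboxylate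
Product: 8 methyl (S)-3-iodo-1-methyl-4-oxocyclohex-2-ene-1-carboxylate
Conditions: I2, pyridine, CH2Cl2, rt
Reagents that add atoms: iodine, II
Why: α-Iodination of the enone by amine addition, iodination of the enolate and elimination places iodine on C10 only.

Step 6
Reactants: 8 methyl (S)-3-iodo-1-methyl-4-oxocyclohex-2-ene-1-carboxylate
Product: 9 methyl (S)-1,3-dimethyl-4-oxocyclohex-2-ene-1-carboxylate
Conditions: MeB(OH)2, PdCl2(dppf) (5 mol%), K3PO4, THF/H2O, 65 °C
Reagents that add atoms: methylboronic acid, CB(O)O
Why: Suzuki–Miyaura methylation of the α-iodoenone installs the C10 methyl, so that the enolate formed in step 13 already carries it on the right carbon.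

Step 7
Reactants: 10 (R)-citronellol
Product: 11 tert-butyl{[(3R)-3,7-dimethyloct-6-en-1-yl]oxy}dimethylsilane
Conditions: TBSCl, imidazole, CH2Cl2, rt
Reagents that add atoms: tert-butyldimethylsilyl chloride, CC(C)(C)[Si](C)(C)Cl
Why: Silylation of the primary alcohol; the silyl ether withstands ozone, ylides, boranes and the Grignard stage.

Step 8
Reactants: 11 tert-butyl{[(3R)-3,7-dimethyloct-6-en-1-yl]oxy}dimethylsilane
Product: 13 (4R)-6-(tert-butyldimethylsilyloxy)-4-methylhexanal, via ozonide 12 (not isolated)
Conditions: O3, CH2Cl2, −78 °C; then PPh3, −78 °C to rt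
Reagents that add atoms: ozone, [O-][O+]=O
Why: Ozonolysis with reductive work-up cleaves the only alkene; the aldehyde carbon becomes C9 and the C13 centre is untouched.

Step 9
Reactants: 13 (4R)-6-(tert-butyldimethylsilyloxy)-4-methylhexanal; 14 2-(triphenylphosphoranylidene)propanal
Product: 15 (2E,6R)-8-(tert-butyldimethylsilyloxy)-2,6-dimethyloct-2-enal
Conditions: toluene, 80 °C
Reagents that add atoms: none
Why: Wittig reaction of a stabilised formyl ylide should give the (E)-trisubstituted enal, forming C8=C9 with the formyl carbon (C7) trans to C11.

Step 10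
Reactants: 15 (2E,6R)-8-(tert-butyldimethylsilyloxy)-2,6-dimethyloct-2-enal
Product: 16 tert-butyl{[(3R,6E)-3,7-dimethylnona-6,8-dien-1-yl]oxy}dimethylsilane
Conditions: Ph3PCH3Br, KOtBu, THF, 0 °C to rt
Reagents that add atoms: methyltriphenylphosphonium bromide, C[P+](c1ccccc1)(c1ccccc1)c1ccccc1.[Br-]
Why: Wittig methylenation adds C6 by 1,2-addition to the enal without touching the C8=C9 geometry.

Step 11
Reactants: 16 tert-butyl{[(3R,6E)-3,7-dimethylnona-6,8-dien-1-yl]oxy}dimethylsilane
Product: 18 (3E,7R)-9-(tert-butyldimethylsilyloxy)-3,7-dimethylnon-3-en-1-ol, via alkylborane 17 (not isolated)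
Conditions: 9-BBN, THF, 0 °C to rt; then NaOH, H2O2, 0 °C
Reagents that add atoms: hydrogen peroxide, OO
Why: Hydroboration–oxidation with a bulky dialkylborane is anti-Markovnikov and confined to the monosubstituted terminus of the diene; the trisubstituted alkene keeps its geometry.

Step 12
Reactants: 18 (3E,7R)-9-(tert-butyldimethylsilyloxy)-3,7-dimethylnon-3-en-1-ol
Product: 19 {[(3R,6E)-9-bromo-3,7-dimethylnon-6-en-1-yl]oxy}(tert-butyl)dimethylsilane
Conditions: CBr4, PPh3, CH2Cl2, 0 °C
Reagents that add atoms: tetrabromomethane, BrC(Br)(Br)Br
Why: Appel bromination of the primary homoallylic alcohol under neutral conditions.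

Step 13
Reactants: 19 {[(3R,6E)-9-bromo-3,7-dimethylnon-6-en-1-yl]oxy}(tert-butyl)dimethylsilane; 9 methyl (S)-1,3-dimethyl-4-oxocyclohex-2-ene-1-carboxylate
Product: 21 methyl (1S,2S)-2-[(3E,7R)-9-(tert-butyldimethylsilyloxy)-3,7-dimethylnon-3-en-1-yl]-1,3-dimethyl-4-(trimethylsilyloxy)cyclohex-3-ene-1-carboxylate, via Grignard reagent 20 (not isolated)
Conditions: Mg, THF, 40 °C; then CuBr·SMe2 (10 mol%), Me3SiCl, DMPU, THF, −78 to −40 °C, add 9
Reagents that add atoms: chlorotrimethylsilane, C[Si](C)(C)Cl
Why: Chlorosilane-accelerated, copper-catalysed conjugate addition of a Grignard reagent forms C5–C6; the alkyl group should enter C5 axially, anti to the pseudoaxial C4 ester and so cis to the C4 methyl, which sets C5. Silylation on oxygen fixes the C1=C10 enolate regiochemistry.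

Step 14
Reactants: 21 methyl (1S,2S)-2-[(3E,7R)-9-(tert-butyldimethylsilyloxy)-3,7-dimethylnon-3-en-1-yl]-1,3-dimethyl-4-(trimethylsilyloxy)cyclohex-3-ene-1-carboxylate
Product: 22 methyl (1S,2S)-2-[(3E,7R)-9-(tert-butyldimethylsilyloxy)-3,7-dimethylnon-3-en-1-yl]-1,3-dimethyl-4-(trifluoromethanesulfonyloxy)cyclohex-3-ene-1-carboxylate
Conditions: PhNTf2, CsF, DME, 0 °C to rt
Reagents that add atoms: N-phenylbis(trifluoromethanesulfonimide), O=S(=O)(N(c1ccccc1)S(=O)(=O)C(F)(F)F)C(F)(F)F
Why: Fluoride releases the enolate from the trimethylsilyl enol ether without equilibration and the triflimide sulfonylates it on oxygen (enol triflate formation); the alkyl tert-butyldimethylsilyl ether is cleaved far more slowly.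

Step 15
Reactants: 22 methyl (1S,2S)-2-[(3E,7R)-9-(tert-butyldimethylsilyloxy)-3,7-dimethylnon-3-en-1-yl]-1,3-dimethyl-4-(trifluoromethanesulfonyloxy)cyclohex-3-ene-1-carboxylate
Product: 23 methyl (1S,2S)-2-[(3E,7R)-9-(tert-butyldimethylsilyloxy)-3,7-dimethylnon-3-en-1-yl]-1,3-dimethylcyclohex-3-ene-1-carboxylate
Conditions: Pd(OAc)2 (5 mol%), PPh3, HCO2H, n-Bu3N, DMF, 60 °C
Reagents that add atoms: none
Why: Palladium-catalysed formate reduction of the enol triflate (oxidative addition to zerovalent palladium, formate to hydride with loss of CO2, reductive elimination) puts hydrogen on C1 and leaves the alkene at C1=C10.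

Step 16
Reactants: 23 methyl (1S,2S)-2-[(3E,7R)-9-(tert-butyldimethylsilyloxy)-3,7-dimethylnon-3-en-1-yl]-1,3-dimethylcyclohex-3-ene-1-carboxylate
Product: 25 methyl (1S,2S)-2-[(3E,7R)-9-acetoxy-3,7-dimethylnon-3-en-1-yl]-1,3-dimethylcyclohex-3-ene-1-carboxylate, via primary alcohol 24 (not isolated)
Conditions: TBAF, THF, 0 °C to rt; then Ac2O, Et3N, DMAP (cat.), rt
Reagents that add atoms: acetic anhydride, CC(=O)OC(C)=O
Why: Fluoride desilylation followed by acetylation in the same flask; the acetate survives strong acid and, once protonated, cannot act as an internal nucleophile.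

Step 17
Reactants: 25 methyl (1S,2S)-2-[(3E,7R)-9-acetoxy-3,7-dimethylnon-3-en-1-yl]-1,3-dimethylcyclohex-3-ene-1-carboxylate
Product: 26 methyl (4S,5S,8R,9S,13R)-15-acetoxyhalim-1(10)-en-18-oate
Conditions: ClSO3H (3 equiv), 2-nitropropane, −78 °C; then Et3N, MeOH, −78 °C
Reagents that add atoms: none
Why: Proposed new method: Markovnikov protonation of the C1=C10 alkene at C1 should give the C10 cation, which C9 of the (E)-alkene attacks in a 6-endo cation–olefin closure of ring B to the trans-fused labdane-type C8 cation; antiperiplanar suprafacial 1,2-shifts of the axial C9–H to C8 and then of the axial C10 methyl to C9 return the charge to C10, and loss of a C1 proton ends the cascade, the closest known reaction types being the acid-promoted bicyclisation of monocyclic 1,5-dienes to trans-decalins and the acid-induced labdane-to-halimane backbone rearrangement. The new C8 centre is set by the hydride shift on the face that H-9 occupied, and that face is fixed by the (E) geometry of the C8=C9 alkene in the chair transition state (C11 equatorial, H-9 axial and anti to the C10 methyl). The new C9 centre is set by the methyl shift on the face that the C10 methyl occupied, and that face is fixed by the C5 centre: with the C5 chain equatorial, C9 bonds to C10 equatorially on the side of the axial C5–H, so the methyl becomes axial and anti to C5–H. The step needs four selectivities: protonation of the ring alkene and not the chain alkene, trans ring fusion, shifts before proton loss, and loss of H from C1 and not from C5. The first two rest on the chair–chair preorganisation imposed by the C5 centre; the shifts are driven by relief of the 1,3-diaxial contact between the C4 methyl and the C10 methyl, and the relay stops at C10 because a further hydride shift would place the charge beside the ester-bearing C4. Loss of H-1 is favoured only kinetically (C5–H is flanked by the quaternary C4 and deactivated by the ester), so the cations are held in superacid, where the protonated carbonyl groups cannot capture them, and are deprotonated in a cold basic quench.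

Step 18
Reactants: 26 methyl (4S,5S,8R,9S,13R)-15-acetoxyhalim-1(10)-en-18-oate
Product: 27 methyl (4S,5S,8R,9S,13R)-15-acetoxy-2-oxohalim-1(10)-en-18-oate
Conditions: CrO3, 3,5-dimethylpyrazole, CH2Cl2, −20 °C
Reagents that add atoms: chromium trioxide, O=[Cr](=O)=O
Why: Allylic C–H oxidation by the CrO3–pyrazole complex at the only allylic methylene (C2) should give the enone; the other allylic hydrogen, on C5, is tertiary and hindered, and 26 has no second alkene.

Step 19
Reactants: 27 methyl (4S,5S,8R,9S,13R)-15-acetoxy-2-oxohalim-1(10)-en-18-oate
Product: 28 methyl (4S,5S,8R,9S,13R)-15-hydroxy-2-oxohalim-1(10)-en-18-oate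
Conditions: K2CO3 (0.2 equiv), MeOH, 0 °C
Reagents that add atoms: none
Why: Base-catalysed transesterification removes the primary acetate; exchange at the methyl ester is degenerate in methanol, and the cold, short treatment is meant to avoid γ-deprotonation at C5.

## Compound list

1 | (E)-1-(dimethylamino)-3-(tert-butyldimethylsilyloxy)buta-1,3-diene | CN(C)/C=C/C(=C)O[Si](C)(C)C(C)(C)C | starting material
2 | methacrolein | CC(=C)C=O | starting material
3 | (1S,2R)-4-(tert-butyldimethylsilyloxy)-2-(dimethylamino)-1-methylcyclohex-3-ene-1-carbaldehyde (endo adduct, formyl cis to the amino group) | O=C[C@@]1(C)CCC(O[Si](C)(C)C(C)(C)C)=C[C@H]1N(C)C | intermediate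
4 | [(1S,2R)-4-(tert-butyldimethylsilyloxy)-2-(dimethylamino)-1-methylcyclohex-3-en-1-yl]methanol | OC[C@@]1(C)CCC(O[Si](C)(C)C(C)(C)C)=C[C@H]1N(C)C | intermediate
5 | (S)-4-(hydroxymethyl)-4-methylcyclohex-2-en-1-one | OC[C@@]1(C)CCC(=O)C=C1 | intermediate
6 | (S)-1-methyl-4-oxocyclohex-2-ene-1-carboxylic acid | OC(=O)[C@@]1(C)CCC(=O)C=C1 | intermediate
7 | methyl (S)-1-methyl-4-oxocyclohex-2-ene-1-carboxylate | COC(=O)[C@@]1(C)CCC(=O)C=C1 | intermediate
8 | methyl (S)-3-iodo-1-methyl-4-oxocyclohex-2-ene-1-carboxylate | COC(=O)[C@@]1(C)CCC(=O)C(I)=C1 | intermediate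
9 | methyl (S)-1,3-dimethyl-4-oxocyclohex-2-ene-1-carboxylate | COC(=O)[C@@]1(C)CCC(=O)C(C)=C1 | intermediate
10 | (R)-citronellol | CC(C)=CCC[C@@H](C)CCO | starting material
11 | tert-butyl{[(3R)-3,7-dimethyloct-6-en-1-yl]oxy}dimethylsilane | CC(C)=CCC[C@@H](C)CCO[Si](C)(C)C(C)(C)C | intermediate
12 | 5-[(3R)-5-(tert-butyldimethylsilyloxy)-3-methylpentyl]-3,3-dimethyl-1,2,4-trioxolane (ozonide, acetal carbon a mixture) | CC1(C)OOC(CC[C@@H](C)CCO[Si](C)(C)C(C)(C)C)O1 | intermediate
13 | (4R)-6-(tert-butyldimethylsilyloxy)-4-methylhexanal | O=CCC[C@@H](C)CCO[Si](C)(C)C(C)(C)C | intermediate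
14 | 2-(triphenylphosphoranylidene)propanal | CC(C=O)=P(c1ccccc1)(c1ccccc1)c1ccccc1 | starting material
15 | (2E,6R)-8-(tert-butyldimethylsilyloxy)-2,6-dimethyloct-2-enal | O=C/C(C)=C/CC[C@@H](C)CCO[Si](C)(C)C(C)(C)C | intermediate
16 | tert-butyl{[(3R,6E)-3,7-dimethylnona-6,8-dien-1-yl]oxy}dimethylsilane | C=C/C(C)=C/CC[C@@H](C)CCO[Si](C)(C)C(C)(C)C | intermediate
17 | 9-[(3E,7R)-9-(tert-butyldimethylsilyloxy)-3,7-dimethylnon-3-en-1-yl]-9-borabicyclo[3.3.1]nonane | B1(CC/C(C)=C/CC[C@@H](C)CCO[Si](C)(C)C(C)(C)C)C2CCCC1CCC2 | intermediate
18 | (3E,7R)-9-(tert-butyldimethylsilyloxy)-3,7-dimethylnon-3-en-1-ol | OCC/C(C)=C/CC[C@@H](C)CCO[Si](C)(C)C(C)(C)C | intermediate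
19 | {[(3R,6E)-9-bromo-3,7-dimethylnon-6-en-1-yl]oxy}(tert-butyl)dimethylsilane | BrCC/C(C)=C/CC[C@@H](C)CCO[Si](C)(C)C(C)(C)C | intermediate
20 | [(3E,7R)-9-(tert-butyldimethylsilyloxy)-3,7-dimethylnon-3-en-1-yl]magnesium bromide | Br[Mg]CC/C(C)=C/CC[C@@H](C)CCO[Si](C)(C)C(C)(C)C | intermediate
21 | methyl (1S,2S)-2-[(3E,7R)-9-(tert-butyldimethylsilyloxy)-3,7-dimethylnon-3-en-1-yl]-1,3-dimethyl-4-(trimethylsilyloxy)cyclohex-3-ene-1-carboxylate | COC(=O)[C@@]1(C)CCC(O[Si](C)(C)C)=C(C)[C@@H]1CC/C(C)=C/CC[C@@H](C)CCO[Si](C)(C)C(C)(C)C | intermediate
22 | methyl (1S,2S)-2-[(3E,7R)-9-(tert-butyldimethylsilyloxy)-3,7-dimethylnon-3-en-1-yl]-1,3-dimethyl-4-(trifluoromethanesulfonyloxy)cyclohex-3-ene-1-carboxylate | COC(=O)[C@@]1(C)CCC(OS(=O)(=O)C(F)(F)F)=C(C)[C@@H]1CC/C(C)=C/CC[C@@H](C)CCO[Si](C)(C)C(C)(C)C | intermediate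
23 | methyl (1S,2S)-2-[(3E,7R)-9-(tert-butyldimethylsilyloxy)-3,7-dimethylnon-3-en-1-yl]-1,3-dimethylcyclohex-3-ene-1-carboxylate | COC(=O)[C@@]1(C)CCC=C(C)[C@@H]1CC/C(C)=C/CC[C@@H](C)CCO[Si](C)(C)C(C)(C)C | intermediate
24 | methyl (1S,2S)-2-[(3E,7R)-9-hydroxy-3,7-dimethylnon-3-en-1-yl]-1,3-dimethylcyclohex-3-ene-1-carboxylate | COC(=O)[C@@]1(C)CCC=C(C)[C@@H]1CC/C(C)=C/CC[C@@H](C)CCO | intermediate
25 | methyl (1S,2S)-2-[(3E,7R)-9-acetoxy-3,7-dimethylnon-3-en-1-yl]-1,3-dimethylcyclohex-3-ene-1-carboxylate | COC(=O)[C@@]1(C)CCC=C(C)[C@@H]1CC/C(C)=C/CC[C@@H](C)CCOC(C)=O | intermediate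
26 | methyl (4S,5S,8R,9S,13R)-15-acetoxyhalim-1(10)-en-18-oate (C8 and C9 methyls cis, both trans to C5–H) | COC(=O)[C@@]1(C)CCC=C2[C@@H]1CC[C@@H](C)[C@]2(C)CC[C@@H](C)CCOC(C)=O | intermediate
27 | methyl (4S,5S,8R,9S,13R)-15-acetoxy-2-oxohalim-1(10)-en-18-oate | COC(=O)[C@@]1(C)CC(=O)C=C2[C@@H]1CC[C@@H](C)[C@]2(C)CC[C@@H](C)CCOC(C)=O | intermediate
28 | methyl (4S,5S,8R,9S,13R)-15-hydroxy-2-oxohalim-1(10)-en-18-oate (CNP0157174.1) | COC(=O)[C@@]1(C)CC(=O)C=C2[C@@H]1CC[C@@H](C)[C@]2(C)CC[C@@H](C)CCO | target

## Step count and least certain steps

Total step count: 19. Longest linear sequence: 13 steps (steps 1 to 6 and 13 to 19; the chain branch, steps 7 to 12 and 13 to 19, is equally long).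

**Step 17 (key step, proposed new method).**
- What may go wrong: proton loss from the C8 cation before the hydride shift, so that the cascade stops at the labdane stage; loss of the C5 proton in place of a C1 proton at the end, giving the tetrasubstituted alkene; and protonation of the chain alkene first. The reason is that every cation on the path has several β-hydrogens, and the protonated C4 ester disfavours charge at C10.
- Fallback (known reaction types, two stages): starting from 25, cyclise under conditions established for monocyclic 1,5-dienes (SnCl4, CH2Cl2, −78 °C) and isolate the trans-fused exocyclic bicyclic alkene F1. Then re-ionise F1 at C8 under conditions known for the labdane-to-halimane backbone rearrangement (BF3·OEt2, CH2Cl2, 0 °C), where H-9 is still in place and the same suprafacial shifts apply. This returns to the route at 26. Each stage can then be tuned alone, and any C5=C10 isomer would be removed on AgNO3-impregnated silica.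

**Step 13.**
- What may go wrong: slow 1,4-addition with competing 1,2-addition, and insufficient facial selectivity. The β-carbon is flanked by a quaternary centre and the enone is α-methylated, and the two faces differ only by methyl against ester.
- Fallback (methyl introduced after the chain): starting from 7 and the Grignard reagent 20, the same copper-catalysed addition to the unmethylated and more reactive enone, which can be run colder, would give the trimethylsilyl enol ether F2. Aminomethylation with Eschenmoser's salt (Me2N=CH2 iodide), then MeI and NaHCO3, would give the 2-methylene ketone F3. Conjugate reduction with LiBH(s-Bu)3 at −78 °C and trapping of the lithium enolate with PhNTf2 would deliver the C10 methyl and the C1=C10 enol triflate regiospecifically, returning to the route at 22. Steps 5 and 6 are then not needed.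

**Step 18.**
- What may go wrong: attack at the tertiary allylic C5–H, or incomplete conversion with over-oxidation, because the alkene is hindered by the quaternary C9.
- Fallback (oxygen delivered through the alkene): starting from 26, epoxidation with mCPBA would give the 1,10-epoxide F4. Opening at C1 with PhSeNa (from (PhSe)2 and NaBH4) would give the hydroxy selenide F5. Oxidation with H2O2 and selenoxide elimination, which can only go towards C2, would give the tertiary allylic alcohol F6. Babler–Dauben oxidative transposition with pyridinium chlorochromate, C5H5NH[CrO3Cl], would then return to the route at 27.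

## Further compounds

F1 | step 17 | methyl 15-acetoxylabd-8(17)-en-18-oate analogue of 26 (trans-fused; C10 methyl anti to C5–H; C9–H syn to C5–H) | COC(=O)[C@@]1(C)CCC[C@]2(C)[C@@H]1CCC(=C)[C@H]2CC[C@@H](C)CCOC(C)=O
F2 | step 13 | methyl (1S,2S)-2-[(3E,7R)-9-(tert-butyldimethylsilyloxy)-3,7-dimethylnon-3-en-1-yl]-1-methyl-4-(trimethylsilyloxy)cyclohex-3-ene-1-carboxylate | COC(=O)[C@@]1(C)CCC(O[Si](C)(C)C)=C[C@@H]1CC/C(C)=C/CC[C@@H](C)CCO[Si](C)(C)C(C)(C)C
F3 | step 13 | methyl (1S,2S)-2-[(3E,7R)-9-(tert-butyldimethylsilyloxy)-3,7-dimethylnon-3-en-1-yl]-1-methyl-3-methylidene-4-oxocyclohexane-1-carboxylate | COC(=O)[C@@]1(C)CCC(=O)C(=C)[C@@H]1CC/C(C)=C/CC[C@@H](C)CCO[Si](C)(C)C(C)(C)C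
F4 | step 18 | 1,10-epoxide of 26 (epoxide face not assigned; both new centres are lost on return to 27) | COC(=O)[C@@]1(C)CCC2OC23[C@@H]1CC[C@@H](C)[C@]3(C)CC[C@@H](C)CCOC(C)=O
F5 | step 18 | 10-hydroxy-1-(phenylselanyl) derivative of 26 (C1 and C10 not assigned) | COC(=O)[C@@]1(C)CCC([Se]c2ccccc2)C3(O)[C@@H]1CC[C@@H](C)[C@]3(C)CC[C@@H](C)CCOC(C)=O
F6 | step 18 | methyl 15-acetoxy-10-hydroxyhalim-1-en-18-oate (tertiary allylic alcohol, C10 not assigned) | COC(=O)[C@@]1(C)CC=CC2(O)[C@@H]1CC[C@@H](C)[C@]2(C)CC[C@@H](C)CCOC(C)=O
A1 | alternative 1 | acyclic siloxytriene enal (E enal, E diene, C8 and C9 set) | O=C/C(C)=C/CC[C@@H](C)[C@@](C)(/C=C/C(=C)O[Si](C)(C)C(C)(C)C)CC[C@@H](C)CCO[Si](C)(C)C(C)(C)C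
A2 | alternative 1 | trans-fused bicyclic C2 silyl enol ether with C4 aldehyde | O=C[C@@]1(C)CC(O[Si](C)(C)C(C)(C)C)=C[C@@H]2[C@@H]1CC[C@@H](C)[C@]2(C)CC[C@@H](C)CCO[Si](C)(C)C(C)(C)C
A3 | alternative 2 | 2-methylcyclohex-2-en-1-one | CC1=CCCCC1=O
A4 | alternative 2 | (E)-5-bromo-3-methylpent-3-en-1-yl tert-butyldimethylsilyl ether | BrC/C=C(\C)CCO[Si](C)(C)C(C)(C)C
A5 | alternative 2 | 2,3-dimethyl-2-alkenylcyclohexanone (C8 and C9 set, C10 ketone) | O=C1CCC[C@@H](C)[C@]1(C)C/C=C(\C)CCO[Si](C)(C)C(C)(C)C
A6 | alternative 3 | ring B 1-vinylcyclohexene diene (C8 and C9 set, chain silyl ether) | C=CC1=CCC[C@@H](C)[C@]1(C)CC[C@@H](C)CCO[Si](C)(C)C(C)(C)C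
A7 | alternative 3 | bicyclic C1=C10 alkene with C4 methyl and aldehyde | O=C[C@@]1(C)CCC=C2[C@@H]1CC[C@@H](C)[C@]2(C)CC[C@@H](C)CCO[Si](C)(C)C(C)(C)C
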